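The numbers come from no measurement; the result is computed.

In north-west at the start, starting material is used by the step to intermediate 0.71 times as fast as by the step to homo dimer.

| setting | west | north-west | south |
|---|---|---|---|
| starting material | 0.30 M (fed, over 1.50 d) | 0.30 M | 0.30 M |
| protic impurity | 0.0900 M | 0.0900 M | 0.0900 M |
| time | 3.0 d | 3.0 d |  |
| remark | a stirred flask in which starting material is dosed at a steady rate over 1.50 d without added volume, worked up at 3.0 d | everything together in a closed stirred flask, run for 3.0 d | one stirred flow tank at steady state, fed with the mixture as stated, mean residence time 3.0 d |

    2 starting material → homo dimer (k1 = 0.073 /M/h)
    starting material + protic impurity → quenched substrate (k2 = 0.10 /M/h)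
    intermediate ⇌ isomer of the product (K3 = 2.3, k3 = 0.041 /h)
    starting material → intermediate (k4 = 0.031 /h)
    intermediate ⇌ target (K5 = 1.6, k5 = 0.085 /h)

- the set-up with the highest amount of intermediate at the outlet or at the end, in percent of the starting material put in ("none" if the first two lie within 2 percentage points) (west / north-west / south / none)
- amount of intermediate at the outlet or at the end, in percent of the starting material put in, west
- amount of intermediate at the outlet or at the end, in percent of the starting material put in, north-west
- amount of intermediate at the outlet or at the end, in percent of the starting material put in, south

- percentages count the starting material that a species holds: one homo dimer counts as two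
- a doubled species enters its step squared and goes two at a time
- the stated concentrations are those of everything mixed, before any reaction; amounts are the same in each set-up
- the feed brings no volume worth counting
- run time (west): 3.0 d

I sort the numbers for north-west by what an error would cost, working in fractions of the charge.

1. First come the two equilibrium speeds. The relaxation half-lives (both ways together, each by its own step) are 0.209 d with target and 0.491 d with isomer of the product, shorter than the 3.0 d run. So I use the equilibrium split of this pool of intermediate, target and isomer as an estimate, and the isomer side, the slower, is where it is least sure.

2. The equilibrium constants count directly. At equilibrium, intermediate holds s = 1/(1 + both constants) of the pool, which is 20.4%. Doubling the isomer constant gives 13.9%.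

3. Let x be the fraction still starting material. Then dx/dt = −ax − bx², with the exponent as written. Here a = 0.0400 /h, with the impurity held at its charge, and b = 0.0438 /h, so r = b/a = 1.09. That hold is crude: the impurity is not in excess, and holding it overstates quenching.

4. Starting material has a half-life of 0.93 d by its first-order step alone, shorter than the run, so I integrate x down to zero. The first-order routes take ln(1 + r)/r, and the step to intermediate takes 77.5% of those. The product is the pool share, 52.3%, the fraction of the charge that reaches the pool.

5. Doubling the dimer constant gives 41.1%. Doubling the impurity gives 45.2%.

6. Pool share times s gives 10.7% for north-west. My reckoning stops at this batch flask.

The forecast gives 14.6% for west, 12% for north-west, 14.3% for south and best none, saying “so both beat the batch flask”. My north-west figure is lower than its 12%.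

The simulation gives 14.1% for west, 12.0% for north-west and 14.3% for south, so best is none, and the forecast stands within its tolerance.

In north-west at 30.0 d, intermediate, target and isomer together hold 54.5%, beside my pool share of 52.3%. In north-west at 3.00 d, isomer of the product over intermediate reads 1.71, below its equilibrium constant 2.3, and intermediate holds 23.2% of the pool, above s. The neighbour flask is north-west with 1.2 M of starting material. The same reckoning raises r to 4.38, so its pool share is 29.8% and its intermediate 6.08%. In the simulation, that neighbour flask holds homo dimer at 63.1% and intermediate at 6.88%.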